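The upper (guibourtinidol) unit is opened at its O1–C8a aryl ether bond. In ring A the C7 hydroxyl sits para to C4a and meta to C8a, so ring A can be drawn from a tyrosine-type 4-alkylphenol: oxidation gives a 4-alkyl-4-hydroxycyclohexa-2,5-dienone, the C2 benzylic hydroxyl adds to its enone carbon (future C8a) and loss of water restores the arene, closing ring C and creating the resorcinol pattern in one operation. The precursor is an open-chain anti-diol monoether carrying a cyclohexadienone in place of ring A. The fisetinidol unit is made the same way; C4 is set in a late Friedel–Crafts union.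

Key step: step 8

Remark: flavan numbering (O1, C2, C3, C4, C4a, C5–C8, C8a) is used for the atoms of both units, also in their open-chain precursors. (S)-3-(4-Hydroxyphenyl)lactic acid 1 is taken as a purchased building block (it is the diazotisation product of L-tyrosine). Compound 15 is carried as a mixture of C4 epimers because both ionise to the same cation 25.

Step 1
Reactants: 1 (S)-2-hydroxy-3-(4-hydroxyphenyl)propanoic acid
Product: 2 (S)-2-hydroxy-3-(4-hydroxyphenyl)-N-methoxy-N-methylpropanamide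
Conditions: MeNHOMe·HCl, EDC·HCl, HOBt, N-methylmorpholine, DMF, 0 °C → rt
Reagents that add atoms: N,O-dimethylhydroxylamine hydrochloride, CNOC.Cl
Why: Carbodiimide/HOBt amide coupling acylates the amine much faster than either hydroxyl group and leaves the stereocentre of 1 (the future C3) untouched.

Step 2
Reactants: 2 (S)-2-hydroxy-3-(4-hydroxyphenyl)-N-methoxy-N-methylpropanamide
Product: 3 (S)-3-[4-(tert-butyldimethylsilyloxy)phenyl]-2-hydroxy-N-methoxy-N-methylpropanamide
Conditions: TBSCl (1.05 equiv), Et3N, CH2Cl2, 0 °C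
Reagents that add atoms: tert-butyldimethylsilyl chloride, CC(C)(C)[Si](C)(C)Cl
Why: Silyl ether formation under amine base should be selective for the more acidic phenol over the hindered secondary alcohol, which marks the future ring A oxygen for later selective release.

Step 3
Reactants: 3 (S)-3-[4-(tert-butyldimethylsilyloxy)phenyl]-2-hydroxy-N-methoxy-N-methylpropanamide
Product: 4 (S)-2-(benzyloxy)-3-[4-(tert-butyldimethylsilyloxy)phenyl]-N-methoxy-N-methylpropanamide
Conditions: BnOC(=NH)CCl3, TfOH (cat.), CH2Cl2/cyclohexane, 0 °C → rt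
Reagents that add atoms: benzyl 2,2,2-trichloroacetimidate, N=C(OCc1ccccc1)C(Cl)(Cl)Cl
Why: Acid-catalysed O-benzylation with the trichloroacetimidate needs no base, so the alpha stereocentre should not epimerise, and the benzyl ether serves later as chelating group and as lasting protection of O3.

Step 4
Reactants: 4 (S)-2-(benzyloxy)-3-[4-(tert-butyldimethylsilyloxy)phenyl]-N-methoxy-N-methylpropanamide; 5 1-(benzyloxy)-4-bromobenzene
Product: 7 (S)-2-(benzyloxy)-1-[4-(benzyloxy)phenyl]-3-[4-(tert-butyldimethylsilyloxy)phenyl]propan-1-one, via [4-(benzyloxy)phenyl]magnesium bromide 6 (not isolated)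
Conditions: Mg, THF, reflux (5 → 6); then 4, THF, −20 → 0 °C; then 1 M HCl
Reagents that add atoms: none
Why: Weinreb ketone synthesis, in which the N-methoxy chelate of the first adduct survives until the acidic quench so that the Grignard reagent adds only once and the alpha stereocentre is not exposed to base as a ketone.

Step 5
Reactants: 7 (S)-2-(benzyloxy)-1-[4-(benzyloxy)phenyl]-3-[4-(tert-butyldimethylsilyloxy)phenyl]propan-1-one
Product: 8 (1R,2S)-2-(benzyloxy)-1-[4-(benzyloxy)phenyl]-3-[4-(tert-butyldimethylsilyloxy)phenyl]propan-1-ol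
Conditions: Zn(BH4)2 (from ZnCl2 and NaBH4), Et2O, −20 → 0 °C
Reagents that add atoms: none
Why: Chelation-controlled (Cram chelate) reduction, in which zinc bridges the carbonyl and benzyloxy oxygens and hydride enters opposite the arylmethyl group, should set the carbinol centre (future C2) as R, anti to the benzyloxy group as the 2,3-trans flavan requires.

Step 6
Reactants: 8 (1R,2S)-2-(benzyloxy)-1-[4-(benzyloxy)phenyl]-3-[4-(tert-butyldimethylsilyloxy)phenyl]propan-1-ol
Product: 9 (1R,2S)-2-(benzyloxy)-1-[4-(benzyloxy)phenyl]-3-(4-hydroxyphenyl)propan-1-ol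
Conditions: TBAF, AcOH, THF, 0 °C
Reagents that add atoms: none
Why: Fluoride-mediated desilylation frees only the ring A phenol, with acetic acid buffering the phenoxide, while the benzyl ethers and the secondary alcohol are inert.

Step 7
Reactants: 9 (1R,2S)-2-(benzyloxy)-1-[4-(benzyloxy)phenyl]-3-(4-hydroxyphenyl)propan-1-ol
Product: 11 4-[(2S,3R)-2-(benzyloxy)-3-[4-(benzyloxy)phenyl]-3-hydroxypropyl]-4-hydroxycyclohexa-2,5-dien-1-one, via 4-hydroperoxycyclohexadienone 10 (not isolated)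
Conditions: Oxone (2KHSO5·KHSO4·K2SO4), NaHCO3, MeCN/H2O, rt; then aq. Na2S2O3
Reagents that add atoms: potassium peroxymonosulfate, [K+].[O-]S(=O)(=O)OO
Why: Oxidative dearomatisation by singlet oxygen (generated from peroxymonosulfate) adds to the phenolate at the para carbon and thiosulfate reduces the hydroperoxide to the p-quinol; because no phenoxonium ion is formed, the side-chain hydroxyl should not spirocyclise and the aryl benzyl ethers are not attacked.

Step 8
Reactants: 11 4-[(2S,3R)-2-(benzyloxy)-3-[4-(benzyloxy)phenyl]-3-hydroxypropyl]-4-hydroxycyclohexa-2,5-dien-1-one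
Product: 13 (2R,3S)-3-(benzyloxy)-2-[4-(benzyloxy)phenyl]chroman-7-ol, via cis-fused oxa-Michael adduct 12 (not isolated)
Conditions: DBU (0.2 equiv), CH2Cl2, rt; then TsOH·H2O (1.5 equiv), rt
Reagents that add atoms: none
Why: Under DBU the free benzylic hydroxyl adds in a 6-exo-trig oxa-Michael fashion to one enone arm of the cyclohexadienone, which forms the O1–C8a bond and gives the cis-fused adduct 12; TsOH then enolises the remaining enone toward C8, the tertiary C4a hydroxyl leaves as water from this arene-hydrate-type dienol and loss of the C8a proton rearomatises the carbocycle to the C7 phenol. The closest known reaction types are the intramolecular oxa-Michael ring closures of p-quinols and the conjugate addition–dehydrative rearomatisation sequence used to functionalise para-substituted phenols meta to the hydroxyl. The only ring closed is the pyran ring (6-exo-trig); the two ring-fusion centres of 12 are transient and are erased on aromatisation, so both diastereotopic enone arms converge on 13 and no new stereocentre has to be controlled, while C2 and C3 are carried over unchanged from 11. The step needs the benzylic hydroxyl to be the only nucleophile able to reach the dienone, which the benzyl ether on the neighbouring oxygen secures (a free hydroxyl there would close a five-membered ring), and it needs the 4-benzyloxybenzylic alcohol not to meet acid in its open form, which is secured by running the Michael addition under base before the acid is added. Should acid reopen the pyran ring at C2 after aromatisation, reclosure should favour the wanted 2,3-trans chroman with both substituents equatorial.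

Step 9
Reactants: 13 (2R,3S)-3-(benzyloxy)-2-[4-(benzyloxy)phenyl]chroman-7-ol
Product: 15 (2R,3S,4RS)-3-(benzyloxy)-2-[4-(benzyloxy)phenyl]-4-methoxychroman-7-ol, via p-quinone methide 14 (not isolated)
Conditions: DDQ (1.05 equiv), CH2Cl2/MeOH (4:1), 0 °C
Reagents that add atoms: methanol, CO
Why: Quinone dehydrogenation of the 4-alkylphenol (C4 is para to the free C7 hydroxyl) gives the p-quinone methide, and 1,6-addition of methanol at C4 restores the phenol; the C4 configuration is irrelevant because this centre is ionised again in step 15.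

Step 10
Reactants: 4 (S)-2-(benzyloxy)-3-[4-(tert-butyldimethylsilyloxy)phenyl]-N-methoxy-N-methylpropanamide; 16 1,2-bis(benzyloxy)-4-bromobenzene
Product: 18 (S)-2-(benzyloxy)-1-[3,4-bis(benzyloxy)phenyl]-3-[4-(tert-butyldimethylsilyloxy)phenyl]propan-1-one, via [3,4-bis(benzyloxy)phenyl]magnesium bromide 17 (not isolated)
Conditions: Mg, THF, reflux (16 → 17); then 4, THF, −20 → 0 °C; then 1 M HCl
Reagents that add atoms: none
Why: Weinreb ketone synthesis as in step 4, with single addition secured by the N-methoxy chelate.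

Step 11
Reactants: 18 (S)-2-(benzyloxy)-1-[3,4-bis(benzyloxy)phenyl]-3-[4-(tert-butyldimethylsilyloxy)phenyl]propan-1-one
Product: 19 (1R,2S)-2-(benzyloxy)-1-[3,4-bis(benzyloxy)phenyl]-3-[4-(tert-butyldimethylsilyloxy)phenyl]propan-1-ol
Conditions: Zn(BH4)2 (from ZnCl2 and NaBH4), Et2O, −20 → 0 °C
Reagents that add atoms: none
Why: Chelation-controlled reduction as in step 5 should set the carbinol centre (future C2 of the fisetinidol unit) as R, anti to the benzyloxy group.

Step 12
Reactants: 19 (1R,2S)-2-(benzyloxy)-1-[3,4-bis(benzyloxy)phenyl]-3-[4-(tert-butyldimethylsilyloxy)phenyl]propan-1-ol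
Product: 20 (1R,2S)-2-(benzyloxy)-1-[3,4-bis(benzyloxy)phenyl]-3-(4-hydroxyphenyl)propan-1-ol
Conditions: TBAF, AcOH, THF, 0 °C
Reagents that add atoms: none
Why: Buffered fluoride desilylation releases only the phenol, as in step 6.

Step 13
Reactants: 20 (1R,2S)-2-(benzyloxy)-1-[3,4-bis(benzyloxy)phenyl]-3-(4-hydroxyphenyl)propan-1-ol
Product: 22 4-[(2S,3R)-2-(benzyloxy)-3-[3,4-bis(benzyloxy)phenyl]-3-hydroxypropyl]-4-hydroxycyclohexa-2,5-dien-1-one, via 4-hydroperoxycyclohexadienone 21 (not isolated)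
Conditions: Oxone (2KHSO5·KHSO4·K2SO4), NaHCO3, MeCN/H2O, rt; then aq. Na2S2O3
Reagents that add atoms: potassium peroxymonosulfate, [K+].[O-]S(=O)(=O)OO
Why: Singlet-oxygen dearomatisation of the phenolate and reduction of the hydroperoxide as in step 7; the catechol dibenzyl ether ring is far less reactive toward singlet oxygen than the phenolate.

Step 14
Reactants: 22 4-[(2S,3R)-2-(benzyloxy)-3-[3,4-bis(benzyloxy)phenyl]-3-hydroxypropyl]-4-hydroxycyclohexa-2,5-dien-1-one
Product: 24 (2R,3S)-3-(benzyloxy)-2-[3,4-bis(benzyloxy)phenyl]chroman-7-ol, via cis-fused oxa-Michael adduct 23 (not isolated)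
Conditions: DBU (0.2 equiv), CH2Cl2, rt; then TsOH·H2O (1.5 equiv), rt
Reagents that add atoms: none
Why: The same 6-exo-trig oxa-Michael addition and acid-promoted dehydrative rearomatisation as in step 8 closes the pyran ring of the fisetinidol unit with C2 and C3 carried over from 22.

Step 15
Reactants: 15 (2R,3S,4RS)-3-(benzyloxy)-2-[4-(benzyloxy)phenyl]-4-methoxychroman-7-ol; 24 (2R,3S)-3-(benzyloxy)-2-[3,4-bis(benzyloxy)phenyl]chroman-7-ol
Product: 26 (2R,3S,4R)-3-(benzyloxy)-2-[4-(benzyloxy)phenyl]-4-[(2R,3S)-3-(benzyloxy)-2-[3,4-bis(benzyloxy)phenyl]-7-hydroxychroman-6-yl]chroman-7-ol, via C4 benzylic cation 25 (not isolated)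
Conditions: 24 (3 equiv), BF3·OEt2, CH2Cl2, −40 → −10 °C
Reagents that add atoms: none
Why: Friedel–Crafts alkylation in which BF3 takes the C4 methoxy group of either epimer of 15 to leave the benzylic cation 25, stabilised by the para C7 hydroxyl and the ortho ring oxygen, which C6 of 24 (ortho to its free hydroxyl, para to O1 and less hindered than C8) should attack on the face anti to the C3 benzyloxy group, setting C4 as R (3,4-trans); the excess of 24 suppresses self-condensation.

Step 16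
Reactants: 26 (2R,3S,4R)-3-(benzyloxy)-2-[4-(benzyloxy)phenyl]-4-[(2R,3S)-3-(benzyloxy)-2-[3,4-bis(benzyloxy)phenyl]-7-hydroxychroman-6-yl]chroman-7-ol
Product: 27 (2R,3S,4R)-4-[(2R,3S)-2-(3,4-dihydroxyphenyl)-3,7-dihydroxychroman-6-yl]-2-(4-hydroxyphenyl)chroman-3,7-diol (guibourtinidol-(4α→6)-fisetinidol)
Conditions: H2 (1 atm), Pd(OH)2/C, THF/MeOH, rt
Reagents that add atoms: none
Why: Catalytic hydrogenolysis should remove the five benzyl ethers without touching any stereocentre and deliver the free octaol.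

Compound list
1 | (S)-2-hydroxy-3-(4-hydroxyphenyl)propanoic acid | OC(=O)[C@@H](O)Cc1ccc(O)cc1 | starting material
2 | (S)-2-hydroxy-3-(4-hydroxyphenyl)-N-methoxy-N-methylpropanamide | CON(C)C(=O)[C@@H](O)Cc1ccc(O)cc1 | intermediate
3 | (S)-3-[4-(tert-butyldimethylsilyloxy)phenyl]-2-hydroxy-N-methoxy-N-methylpropanamide | CON(C)C(=O)[C@@H](O)Cc1ccc(O[Si](C)(C)C(C)(C)C)cc1 | intermediate
4 | (S)-2-(benzyloxy)-3-[4-(tert-butyldimethylsilyloxy)phenyl]-N-methoxy-N-methylpropanamide | CON(C)C(=O)[C@@H](OCc1ccccc1)Cc1ccc(O[Si](C)(C)C(C)(C)C)cc1 | intermediate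
5 | 1-(benzyloxy)-4-bromobenzene | Brc1ccc(OCc2ccccc2)cc1 | starting material
6 | [4-(benzyloxy)phenyl]magnesium bromide | Br[Mg]c1ccc(OCc2ccccc2)cc1 | intermediate
7 | (S)-2-(benzyloxy)-1-[4-(benzyloxy)phenyl]-3-[4-(tert-butyldimethylsilyloxy)phenyl]propan-1-one | O=C(c1ccc(OCc2ccccc2)cc1)[C@@H](OCc1ccccc1)Cc1ccc(O[Si](C)(C)C(C)(C)C)cc1 | intermediate
8 | (1R,2S)-2-(benzyloxy)-1-[4-(benzyloxy)phenyl]-3-[4-(tert-butyldimethylsilyloxy)phenyl]propan-1-ol | O[C@H](c1ccc(OCc2ccccc2)cc1)[C@@H](OCc1ccccc1)Cc1ccc(O[Si](C)(C)C(C)(C)C)cc1 | intermediate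
9 | (1R,2S)-2-(benzyloxy)-1-[4-(benzyloxy)phenyl]-3-(4-hydroxyphenyl)propan-1-ol | O[C@H](c1ccc(OCc2ccccc2)cc1)[C@@H](OCc1ccccc1)Cc1ccc(O)cc1 | intermediate
10 | 4-[(2S,3R)-2-(benzyloxy)-3-[4-(benzyloxy)phenyl]-3-hydroxypropyl]-4-hydroperoxycyclohexa-2,5-dien-1-one | O[C@H](c1ccc(OCc2ccccc2)cc1)[C@@H](OCc1ccccc1)CC1(OO)C=CC(=O)C=C1 | intermediate
11 | 4-[(2S,3R)-2-(benzyloxy)-3-[4-(benzyloxy)phenyl]-3-hydroxypropyl]-4-hydroxycyclohexa-2,5-dien-1-one | O[C@H](c1ccc(OCc2ccccc2)cc1)[C@@H](OCc1ccccc1)CC1(O)C=CC(=O)C=C1 | intermediate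
12 | (2R,3S)-3-(benzyloxy)-2-[4-(benzyloxy)phenyl]-4a-hydroxy-2,3,4,4a,8,8a-hexahydro-7H-chromen-7-one (cis-fused, either ring-fusion diastereomer) | O=C1C=CC2(O)C[C@H](OCc3ccccc3)[C@@H](c3ccc(OCc4ccccc4)cc3)OC2C1 | intermediate
13 | (2R,3S)-3-(benzyloxy)-2-[4-(benzyloxy)phenyl]chroman-7-ol | Oc1ccc2C[C@H](OCc3ccccc3)[C@@H](c3ccc(OCc4ccccc4)cc3)Oc2c1 | intermediate
14 | (2R,3S)-3-(benzyloxy)-2-[4-(benzyloxy)phenyl]-2,3-dihydro-7H-chromen-7-one (p-quinone methide) | O=C1C=CC2=C[C@H](OCc3ccccc3)[C@@H](c3ccc(OCc4ccccc4)cc3)OC2=C1 | intermediate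
15 | (2R,3S,4RS)-3-(benzyloxy)-2-[4-(benzyloxy)phenyl]-4-methoxychroman-7-ol | Oc1ccc2C(OC)[C@H](OCc3ccccc3)[C@@H](c3ccc(OCc4ccccc4)cc3)Oc2c1 | intermediate
16 | 1,2-bis(benzyloxy)-4-bromobenzene | Brc1ccc(OCc2ccccc2)c(OCc2ccccc2)c1 | starting material
17 | [3,4-bis(benzyloxy)phenyl]magnesium bromide | Br[Mg]c1ccc(OCc2ccccc2)c(OCc2ccccc2)c1 | intermediate
18 | (S)-2-(benzyloxy)-1-[3,4-bis(benzyloxy)phenyl]-3-[4-(tert-butyldimethylsilyloxy)phenyl]propan-1-one | O=C(c1ccc(OCc2ccccc2)c(OCc2ccccc2)c1)[C@@H](OCc1ccccc1)Cc1ccc(O[Si](C)(C)C(C)(C)C)cc1 | intermediate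
19 | (1R,2S)-2-(benzyloxy)-1-[3,4-bis(benzyloxy)phenyl]-3-[4-(tert-butyldimethylsilyloxy)phenyl]propan-1-ol | O[C@H](c1ccc(OCc2ccccc2)c(OCc2ccccc2)c1)[C@@H](OCc1ccccc1)Cc1ccc(O[Si](C)(C)C(C)(C)C)cc1 | intermediate
20 | (1R,2S)-2-(benzyloxy)-1-[3,4-bis(benzyloxy)phenyl]-3-(4-hydroxyphenyl)propan-1-ol | O[C@H](c1ccc(OCc2ccccc2)c(OCc2ccccc2)c1)[C@@H](OCc1ccccc1)Cc1ccc(O)cc1 | intermediate
21 | 4-[(2S,3R)-2-(benzyloxy)-3-[3,4-bis(benzyloxy)phenyl]-3-hydroxypropyl]-4-hydroperoxycyclohexa-2,5-dien-1-one | O[C@H](c1ccc(OCc2ccccc2)c(OCc2ccccc2)c1)[C@@H](OCc1ccccc1)CC1(OO)C=CC(=O)C=C1 | intermediate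
22 | 4-[(2S,3R)-2-(benzyloxy)-3-[3,4-bis(benzyloxy)phenyl]-3-hydroxypropyl]-4-hydroxycyclohexa-2,5-dien-1-one | O[C@H](c1ccc(OCc2ccccc2)c(OCc2ccccc2)c1)[C@@H](OCc1ccccc1)CC1(O)C=CC(=O)C=C1 | intermediate
23 | (2R,3S)-3-(benzyloxy)-2-[3,4-bis(benzyloxy)phenyl]-4a-hydroxy-2,3,4,4a,8,8a-hexahydro-7H-chromen-7-one (cis-fused, either ring-fusion diastereomer) | O=C1C=CC2(O)C[C@H](OCc3ccccc3)[C@@H](c3ccc(OCc4ccccc4)c(OCc4ccccc4)c3)OC2C1 | intermediate
24 | (2R,3S)-3-(benzyloxy)-2-[3,4-bis(benzyloxy)phenyl]chroman-7-ol | Oc1ccc2C[C@H](OCc3ccccc3)[C@@H](c3ccc(OCc4ccccc4)c(OCc4ccccc4)c3)Oc2c1 | intermediate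
25 | (2R,3S)-3-(benzyloxy)-2-[4-(benzyloxy)phenyl]-7-hydroxychroman-4-ylium (C4 benzylic cation) | Oc1ccc2[CH+][C@H](OCc3ccccc3)[C@@H](c3ccc(OCc4ccccc4)cc3)Oc2c1 | intermediate
26 | (2R,3S,4R)-3-(benzyloxy)-2-[4-(benzyloxy)phenyl]-4-[(2R,3S)-3-(benzyloxy)-2-[3,4-bis(benzyloxy)phenyl]-7-hydroxychroman-6-yl]chroman-7-ol | C(c1ccccc1)Oc1ccc(cc1)[C@H]1Oc2cc(O)ccc2[C@@H](c2cc3c(cc2O)O[C@H](c2ccc(OCc4ccccc4)c(OCc4ccccc4)c2)[C@@H](OCc2ccccc2)C3)[C@@H]1OCc1ccccc1 | intermediate
27 | (2R,3S,4R)-4-[(2R,3S)-2-(3,4-dihydroxyphenyl)-3,7-dihydroxychroman-6-yl]-2-(4-hydroxyphenyl)chroman-3,7-diol | Oc1ccc([C@H]2Oc3cc(O)ccc3[C@@H](c3cc4c(cc3O)O[C@H](c3ccc(O)c(O)c3)[C@@H](O)C4)[C@@H]2O)cc1 | target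

Total step count: 16. Longest linear sequence: 11 steps (steps 1–9, 15 and 16; the fisetinidol branch, steps 10–14, joins at step 15).

Steps most likely to fail

Step 8 (and its twin, step 14). The oxa-Michael adduct may revert under acid faster than it loses water, or the open-chain benzylic alcohol may ionise, so that ring closure and rearomatisation do not run to completion. The fallback sets out from 9 and comes back at 13, forming the same aryl ether bond by intramolecular addition of an alkoxide to an aryne. Bromination of 9 ortho to the phenolic hydroxyl (NBS, cat. iPr2NH, CH2Cl2, 0 °C) would give (1R,2S)-2-(benzyloxy)-1-[4-(benzyloxy)phenyl]-3-(3-bromo-4-hydroxyphenyl)propan-1-ol F1. Phenol-selective protection (MOMCl, K2CO3, acetone) would give (1R,2S)-2-(benzyloxy)-1-[4-(benzyloxy)phenyl]-3-[3-bromo-4-(methoxymethoxy)phenyl]propan-1-ol F2. Lithium 2,2,6,6-tetramethylpiperidide (3 equiv, THF, −78 → 0 °C) would eliminate LiBr to the 3-alkoxyaryne, and the lithium alkoxide should add at the aryne carbon next to the side chain, the position favoured both by the tether and by the alkoxy group, to give (2R,3S)-3-(benzyloxy)-2-[4-(benzyloxy)phenyl]-7-(methoxymethoxy)chroman F3. HCl in MeOH would remove the methoxymethyl group and deliver 13. The same detour from 20 would serve for step 14.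

Step 15. The electrophile may condense with its own phenolic ring A, attack may occur at C8 of 24, and facial selectivity at C4 may be incomplete or eroded by acid-promoted re-ionisation of the new bond. The fallback sets out from 15 and comes back at 26, replacing Lewis-acid ionisation of an ether by thiophilic activation of a thioether. Thiolysis of 15 (BnSH, AcOH, CH2Cl2, rt) would give (2R,3R,4RS)-3-(benzyloxy)-2-[4-(benzyloxy)phenyl]-4-(benzylsulfanyl)chroman-7-ol F7 (same spatial arrangement at C2 and C3 as 15; the C3 descriptor changes by priority only). Treatment of F7 with AgBF4 (THF, 0 °C) in the presence of excess 24 should release the same C4 cation 25 without a boron Lewis acid that could re-ionise the product, and give 26.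

Step 9. The phenol may be over-oxidised, hydride may be abstracted at C2, or the quinone methide may tautomerise to the flav-3-ene before methanol traps it. The fallback sets out from 13 and comes back at 27, activating C4 by hydride abstraction from a fully etherified flavan. Benzylation of 13 (BnBr, K2CO3, DMF) would give (2R,3S)-3,7-bis(benzyloxy)-2-[4-(benzyloxy)phenyl]chroman F4. DDQ with 2-ethoxyethanol (CH2Cl2, rt) would give (2R,3S,4RS)-3,7-bis(benzyloxy)-2-[4-(benzyloxy)phenyl]-4-(2-ethoxyethoxy)chroman F5. Coupling of F5 with 24 (3 equiv, TMSOTf, CH2Cl2, −78 °C) should give (2R,3S,4R)-3,7-bis(benzyloxy)-2-[4-(benzyloxy)phenyl]-4-[(2R,3S)-3-(benzyloxy)-2-[3,4-bis(benzyloxy)phenyl]-7-hydroxychroman-6-yl]chroman F6. Hydrogenolysis of F6 under the conditions of step 16 would give 27.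

Further compounds
F1 | step 8 | (1R,2S)-2-(benzyloxy)-1-[4-(benzyloxy)phenyl]-3-(3-bromo-4-hydroxyphenyl)propan-1-ol | O[C@H](c1ccc(OCc2ccccc2)cc1)[C@@H](OCc1ccccc1)Cc1ccc(O)c(Br)c1
F2 | step 8 | (1R,2S)-2-(benzyloxy)-1-[4-(benzyloxy)phenyl]-3-[3-bromo-4-(methoxymethoxy)phenyl]propan-1-ol | O[C@H](c1ccc(OCc2ccccc2)cc1)[C@@H](OCc1ccccc1)Cc1ccc(OCOC)c(Br)c1
F3 | step 8 | (2R,3S)-3-(benzyloxy)-2-[4-(benzyloxy)phenyl]-7-(methoxymethoxy)chroman | COCOc1ccc2C[C@H](OCc3ccccc3)[C@@H](c3ccc(OCc4ccccc4)cc3)Oc2c1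
F4 | step 9 | (2R,3S)-3,7-bis(benzyloxy)-2-[4-(benzyloxy)phenyl]chroman | C(c1ccccc1)Oc1ccc2C[C@H](OCc3ccccc3)[C@@H](c3ccc(OCc4ccccc4)cc3)Oc2c1
F5 | step 9 | (2R,3S,4RS)-3,7-bis(benzyloxy)-2-[4-(benzyloxy)phenyl]-4-(2-ethoxyethoxy)chroman | C(c1ccccc1)Oc1ccc2C(OCCOCC)[C@H](OCc3ccccc3)[C@@H](c3ccc(OCc4ccccc4)cc3)Oc2c1
F6 | step 9 | (2R,3S,4R)-3,7-bis(benzyloxy)-2-[4-(benzyloxy)phenyl]-4-[(2R,3S)-3-(benzyloxy)-2-[3,4-bis(benzyloxy)phenyl]-7-hydroxychroman-6-yl]chroman | C(c1ccccc1)Oc1ccc(cc1)[C@H]1Oc2cc(OCc3ccccc3)ccc2[C@@H](c2cc3c(cc2O)O[C@H](c2ccc(OCc4ccccc4)c(OCc4ccccc4)c2)[C@@H](OCc2ccccc2)C3)[C@@H]1OCc1ccccc1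
F7 | step 15 | (2R,3R,4RS)-3-(benzyloxy)-2-[4-(benzyloxy)phenyl]-4-(benzylsulfanyl)chroman-7-ol | Oc1ccc2C(SCc3ccccc3)[C@H](OCc3ccccc3)[C@@H](c3ccc(OCc4ccccc4)cc3)Oc2c1
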